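The route cuts C9–C10, the bond joining the acyloin carbinol of ring B to the ring-fusion carbon. Because C9 of the C8/C9 acyloin is bonded directly to C10, an α-keto aldehyde (C8, C9) hanging from quaternary C5 can add to a ring A alkene C10=C1 in a type 1 carbonyl-ene reaction. One operation closes ring B, makes C9–C10, leaves ketone and carbinol at their final oxidation levels and fixes the cis ring fusion. The precursor is a cyclohexene with the C3 silyl ether, the cis C4/C5 methyl pair and a 3,4-dioxobutyl chain on C5. C9 is expected to emerge epimeric and is equilibrated afterwards.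

Key step: step 14

Conventions: eremophilane numbering is used for all intermediates (ring A: C1–C5, C10; chain or ring B: C6–C9; methyls C14 on C5 and C15 on C4; side chain C11–C13). β is the face of ring A that carries C14, α the opposite face.
Assumption: a commercial (S)-selective ketoreductase accepts diketone 4 in the same sense as whole-cell yeast reductions of 2-alkyl-2-methylcyclohexane-1,3-diones.
Stereochemical remark: in a concerted ene process the hydrogen can only come from C2, which lies on the C5 side of C10=C1. O9 must therefore lie over ring A, so 18 is drawn with the hydroxyl α (trans to H10), and C9 is brought to β in step 17.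
Protecting groups: TBS at C3 (removed first, by acid), TIPS at C9, TBDPS at C12.

Step 1
Reactants: 1 2-methylcyclohexane-1,3-dione; 2 methyl vinyl ketone
Product: 3 2-methyl-2-(3-oxobutyl)cyclohexane-1,3-dione
Conditions: H2O, AcOH (cat.), 75 °C
Reagents that add atoms: none
Why: Michael addition of the stabilised dione enolate to the enone; C-alkylation at the methyl-bearing carbon builds the still prochiral quaternary C5 together with all four chain carbons C6–C9.

Step 2
Reactants: 3 2-methyl-2-(3-oxobutyl)cyclohexane-1,3-dione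
Product: 4 2-methyl-2-[2-(2-methyl-1,3-dioxolan-2-yl)ethyl]cyclohexane-1,3-dione
Conditions: Me3SiOCH2CH2OSiMe3, Me3SiOTf (cat.), CH2Cl2, −78 °C
Reagents that add atoms: 1,2-bis(trimethylsilyloxy)ethane, C[Si](C)(C)OCCO[Si](C)(C)C
Why: Silyl-triflate-catalysed ketalisation under kinetic control; only the unhindered side-chain ketone should react, the ring carbonyls beside the quaternary carbon stay free, and the low temperature avoids acid-induced aldol closure.

Step 3
Reactants: 4 2-methyl-2-[2-(2-methyl-1,3-dioxolan-2-yl)ethyl]cyclohexane-1,3-dione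
Product: 5 (2S,3S)-3-hydroxy-2-methyl-2-[2-(2-methyl-1,3-dioxolan-2-yl)ethyl]cyclohexan-1-one (C4 ketone; 10α-OH; C14 β; chain α)
Conditions: NADPH-dependent (S)-selective ketoreductase, NADP+ (cat.), i-PrOH, phosphate buffer pH 7, 30 °C
Reagents that add atoms: none
Why: Enzymatic desymmetrising carbonyl reduction, a known reaction of 2,2-disubstituted cyclohexane-1,3-diones; the enzyme selects one enantiotopic carbonyl and one of its faces, which fixes C5 (methyl β, chain α) and gives the C10 carbinol α, cis to the chain.

Step 4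
Reactants: 5 (2S,3S)-hydroxy ketone
Product: 6 C4 2,4,6-triisopropylbenzenesulfonylhydrazone of 5 (N–N bond syn to C3)
Conditions: 2,4,6-triisopropylbenzenesulfonohydrazide, THF, 4 Å sieves, rt to 40 °C
Reagents that add atoms: 2,4,6-triisopropylbenzenesulfonohydrazide, CC(C)c1cc(C(C)C)c(S(=O)(=O)NN)c(C(C)C)c1
Why: Hydrazone condensation at the only ketone without added acid, so the ketal survives; C3 is the only α-carbon with hydrogens, which makes the next deprotonation regiochemically unambiguous.

Step 5
Reactants: 6 C4 sulfonylhydrazone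
Product: 8 2,3-dimethyl-2-[2-(2-methyl-1,3-dioxolan-2-yl)ethyl]cyclohex-3-en-1-ol (C3=C4; C15 on C4; 10α-OH; C14 β), via C4 vinyllithium C10 alkoxide 7 (not isolated)
Conditions: n-BuLi (3.3 equiv), TMEDA, THF, −78 to 0 °C; MeI (1.1 equiv), −78 °C
Reagents that add atoms: iodomethane, CI
Why: Shapiro reaction; loss of sulfinate and N2 from the dianion gives the C4 vinyllithium, which iodomethane alkylates faster than the hindered alkoxide, installing C15 and the C3=C4 alkene without touching a stereocentre.

Step 6
Reactants: 8 homoallylic alcohol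
Product: 9 3α,4α-epoxide of 8
Conditions: VO(acac)2 (cat.), t-BuOOH, CH2Cl2, 0 °C to rt
Reagents that add atoms: tert-butyl hydroperoxide, CC(C)(C)OO
Why: Hydroxyl-directed vanadium-catalysed epoxidation of a homoallylic cyclohexenol; the peroxide bound to the vanadium alkoxide of the 10α-oxygen is delivered to the α face, which sets the C3–O bond α.

Step 7
Reactants: 9 3α,4α-epoxy alcohol
Product: 10 3α,10α-diol with exocyclic C4=C15 methylene
Conditions: LiNEt2 (3.5 equiv), Et2O–hexane, reflux
Reagents that add atoms: none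
Why: Base-induced epoxide to allylic alcohol isomerisation (syn β-elimination); the amide removes a proton from the unhindered C15 methyl (C5 has none) and the C4–O bond breaks, so the C3–O bond and its α configuration are kept.

Step 8
Reactants: 10 allylic diol
Product: 11 3α,10α-diol with 4β-methyl (H4 α)
Conditions: [Ir(cod)(PCy3)(py)]PF6 (5 mol %), H2 (1 atm), CH2Cl2, rt
Reagents that add atoms: none
Why: Hydroxyl-directed homogeneous hydrogenation; the cationic iridium catalyst is held by the α-hydroxyls at C3 and C10 and adds H2 to the α face of C4=C15, putting H4 α and methyl C15 β, cis to C14 and trans to O3.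

Step 9
Reactants: 11 3α,10α-diol
Product: 12 3α-TBS ether of 11 (10α-OH free)
Conditions: t-BuMe2SiCl (1.1 equiv), imidazole, DMF, 0 °C to rt
Reagents that add atoms: tert-butyldimethylsilyl chloride, CC(C)(C)[Si](C)(C)Cl
Why: Sterically controlled silylation; the equatorial C3 hydroxyl reacts while the axial, neopentyl C10 hydroxyl next to quaternary C5 should not.

Step 10
Reactants: 12 mono-TBS ether
Product: 13 ring A cyclohexene C10=C1 (3α-OTBS; 4β,5β-dimethyl; ketal chain α on C5)
Conditions: POCl3, pyridine, 60 °C
Reagents that add atoms: none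
Why: E2 dehydration through the dichlorophosphate; the C10–O bond is axial and antiperiplanar to axial H1β, C5 has no hydrogen so only C10=C1 can form, and the basic medium disfavours ionisation with methyl shift.

Step 11
Reactants: 13 cyclohexene ketal
Product: 14 methyl ketone (3-oxobutyl chain on C5)
Conditions: pyridinium p-toluenesulfonate, acetone–H2O, 50 °C
Reagents that add atoms: water, O
Why: Mild acid-catalysed ketal hydrolysis, which the secondary TBS ether and the isolated alkene tolerate.

Step 12
Reactants: 14 methyl ketone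
Product: 16 α-hydroxy ketone (4-hydroxy-3-oxobutyl chain; C9–OH), via terminal potassium enolate 15 (not isolated)
Conditions: KN(SiMe3)2, THF, −78 °C; 2-(phenylsulfonyl)-3-phenyloxaziridine, −78 °C
Reagents that add atoms: 2-(phenylsulfonyl)-3-phenyloxaziridine, O=S(=O)(c1ccccc1)N1OC1c1ccccc1
Why: Kinetic deprotonation of the methyl group by the bulky amide followed by electrophilic enolate hydroxylation with an N-sulfonyloxaziridine; this oxidises C9 only, whereas SeO2 would also attack C7 and allylic C2.

Step 13
Reactants: 16 α-hydroxy ketone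
Product: 17 α-keto aldehyde (3α-OTBS cyclohexene C10=C1 with 3,4-dioxobutyl chain on C5)
Conditions: Dess–Martin periodinane, CH2Cl2, 0 °C to rt; toluene azeotrope, used at once
Reagents that add atoms: none
Why: Dess–Martin oxidation of the primary ketol under water-free conditions leaves alkene and silyl ether untouched, and the glyoxal is dried and used immediately because such aldehydes hydrate and oligomerise.

Step 14
Reactants: 17 α-keto aldehyde
Product: 18 cis-fused 9α-hydroxy-8-oxo-octalin with C1=C2 (3α-OTBS; H10 β; 4β,5β-dimethyl)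
Conditions: Me2AlCl (1.5 equiv), CH2Cl2, −78 to −40 °C; aq. HCl work-up
Reagents that add atoms: none
Why: Me2AlCl binds the aldehyde oxygen at one point only, C10 of the ring A alkene attacks C9 while the pseudoaxial α-hydrogen on C2 passes to that oxygen in a concerted but asynchronous six-centre process that moves the alkene to C1=C2, and the new alcohol is trapped as its aluminium alkoxide with loss of methane so no protic acid reaches the now allylic silyl ether. The closest known reaction type is the Lewis acid-promoted type 1 intramolecular carbonyl-ene cyclisation of glyoxylate-like aldehydes. The new six-membered ring B forms in a 6-exo mode (exo at both π bonds) through a chair-shaped array in which the chain leaves C5 pseudoequatorially and C9 reaches C10 axially, a geometry available in the favoured half-chair (OTBS and C15 equatorial, H2α pseudoaxial). C10 is controlled by the three-atom tether, which sits on the α face of C5 and can deliver C9 only to the α face of C10, giving the cis fusion with H10 β, syn to C14. C9 is controlled by the suprafacial hydrogen transfer: C2 lies on the C5 side of C10=C1, so the aldehyde oxygen must point over ring A and ends α, axial on ring B and trans to H10, which is the C9 epimer of the target and is corrected in step 17. The step needs aldehyde over ketone chemoselectivity, secured by the far higher electrophilicity of the formyl group, attack at C10 rather than C1, secured because C1 would demand a bridged seven-membered ring, and a non-chelating Lewis acid, since a chelated s-cis dicarbonyl would swing O9 away from H2.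

Step 15
Reactants: 18 ene product
Product: 19 9α-TIPS ether of 18
Conditions: i-Pr3SiOTf, 2,6-lutidine, CH2Cl2, 0 °C to rt
Reagents that add atoms: triisopropylsilyl triflate, CC(C)[Si](C(C)C)(C(C)C)OS(=O)(=O)C(F)(F)F
Why: Silyl triflate silylation of a hindered secondary alcohol, done on the octalin where the flat C1=C2 unit leaves room under ring A; TIPS is chosen because it resists migration and outlasts TBS in acid.

Step 16
Reactants: 19 silylated octalin
Product: 20 9α-OTIPS cis-decal-8-one (3α-OTBS)
Conditions: H2 (1 atm), Pd/C (10 wt %), EtOAc, rt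
Reagents that add atoms: none
Why: Heterogeneous hydrogenation of the cis-disubstituted C1=C2 alkene; no stereocentre is formed, and ketone and silyl ethers are inert in ethyl acetate.

Step 17
Reactants: 20 9α-OTIPS decalone
Product: 21 9β-OTIPS cis-decal-8-one (3α-OTBS; O9 cis to H10)
Conditions: DBU (0.5 equiv), toluene, 80 °C
Reagents that add atoms: none
Why: Base-catalysed epimerisation through the C8–C9 enolate under thermodynamic control; the axial 9α-silyloxy group is syn-diaxial to C4 inside the fold of the cis-decalin whereas the 9β group is equatorial, C10 is not acidic so the ring fusion is safe, and any 9β material formed in step 14 converges here.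

Step 18
Reactants: 22 hydroxyacetone
Product: 23 1-(tert-butyldiphenylsilyloxy)propan-2-one
Conditions: t-BuPh2SiCl, imidazole, CH2Cl2, 0 °C to rt
Reagents that add atoms: tert-butyldiphenylsilyl chloride, CC(C)(C)[Si](Cl)(c1ccccc1)c1ccccc1
Why: Standard silylation of a primary alcohol; TBDPS is chosen so that C12–O survives the later acidic removal of the C3 TBS group.

Step 19
Reactants: 21 9β-OTIPS decalone; 23 1-(tert-butyldiphenylsilyloxy)propan-2-one
Product: 25 C7 aldol adduct (tertiary carbinol C11; mixture at C7 and C11), via C7=C8 lithium enolate 24 (not isolated)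
Conditions: LiN(i-Pr)2, THF, −78 °C; 23, −78 °C; AcOH quench at −78 °C
Reagents that add atoms: none
Why: Kinetic enolisation at the C7 methylene rather than at the shielded C9–H, then aldol addition to the inductively activated α-silyloxy ketone; the cold acidic quench blocks retro-aldol, and the new centres C7 and C11 are erased in the next step.

Step 20
Reactants: 25 aldol adduct
Product: 27 (Z)-7(11)-alkylidene enone (C12–OTBDPS cis to C8; C13 cis to C6), via C11 mesylate 26 (not isolated)
Conditions: MsCl, Et3N, CH2Cl2, 0 °C; then DBU, rt to 40 °C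
Reagents that add atoms: none
Why: Mesylation and E1cB elimination; DBU equilibrates the alkylidene through the extended enolate, the bulkier CH2OTBDPS arm should settle beside the flat C8 carbonyl (Z) rather than against C6H2 next to quaternary C5, and any E isomer is separated and resubmitted to DBU.

Step 21
Reactants: 27 (Z)-enone
Product: 28 3α-alcohol of 27 (9β-OTIPS and C12–OTBDPS kept)
Conditions: camphor-10-sulfonic acid (cat.), MeOH–CH2Cl2, 0 °C
Reagents that add atoms: none
Why: Acid-catalysed methanolysis distinguishes silyl ethers by bulk and oxygen basicity; the secondary TBS ether leaves while the TIPS ether next to the ketone and the TBDPS ether stay.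

Step 22
Reactants: 29 (E)-oct-2-enal
Product: 30 (E)-non-3-en-1-yne
Conditions: Me3SiCHN2, LiN(i-Pr)2, THF, −78 °C to rt
Reagents that add atoms: trimethylsilyldiazomethane, C[Si](C)(C)C=[N+]=[N-]
Why: Colvin rearrangement; addition of the lithiated diazo compound, loss of silanolate and N2, and a 1,2-hydrogen shift of the alkylidene carbene give the terminal alkyne, with no alcohol present that could add to the enal and with the E alkene untouched.

Step 23
Reactants: 30 (E)-non-3-en-1-yne
Product: 32 (1E,3E)-1-iodo-2-methylnona-1,3-diene, via alkenylalane 31 (not isolated)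
Conditions: AlMe3, Cp2ZrCl2 (0.25 equiv), CH2Cl2, 0 °C to rt; I2, THF, −30 °C
Reagents that add atoms: trimethylaluminium, C[Al](C)C; iodine, [I][I]
Why: Zirconium-catalysed methylalumination (Negishi carboalumination) adds methyl and aluminium syn, with aluminium on the terminal carbon, and iodinolysis with retention gives the E trisubstituted alkenyl iodide.

Step 24
Reactants: 32 dienyl iodide; 33 acrylic acid
Product: 34 (2E,4E,6E)-5-methyldodeca-2,4,6-trienoic acid
Conditions: Pd(OAc)2 (5 mol %), P(o-tol)3, Et3N, MeCN, 60 °C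
Reagents that add atoms: none
Why: Heck reaction of an alkenyl iodide with acrylic acid; syn insertion and syn β-hydride elimination create the new E alkene while the iodide geometry is retained.

Step 25
Reactants: 28 3α-alcohol; 34 trienoic acid
Product: 35 3α-trienoate with 9β-OTIPS and C12–OTBDPS
Conditions: EDC·HCl, DMAP, CH2Cl2, 0 °C to rt
Reagents that add atoms: none
Why: Steglich-type carbodiimide/DMAP esterification of the only free hydroxyl; the C3–O bond is not broken, so the α configuration is retained.

Step 26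
Reactants: 35 bis-silyl ether
Product: 36 target CNP0226738.1
Conditions: Bu4NF, AcOH (1:1), THF, 0 °C to rt
Reagents that add atoms: none
Why: Fluoride-mediated desilylation buffered with acetic acid; the near-neutral medium avoids ketol isomerisation and ester cleavage as well as acid-induced cyclodehydration of the (Z)-γ-hydroxy enone to a furan.

Compound list
1 | 2-methylcyclohexane-1,3-dione | CC1C(=O)CCCC1=O | starting material
2 | methyl vinyl ketone | CC(=O)C=C | starting material
3 | 2-methyl-2-(3-oxobutyl)cyclohexane-1,3-dione | CC(=O)CCC1(C)C(=O)CCCC1=O | intermediate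
4 | 2-methyl-2-[2-(2-methyl-1,3-dioxolan-2-yl)ethyl]cyclohexane-1,3-dione | CC1(CCC2(C)C(=O)CCCC2=O)OCCO1 | intermediate
5 | (2S,3S)-3-hydroxy-2-methyl-2-[2-(2-methyl-1,3-dioxolan-2-yl)ethyl]cyclohexan-1-one | C[C@@]1(CCC2(C)OCCO2)C(=O)CCC[C@@H]1O | intermediate
6 | C4 2,4,6-triisopropylbenzenesulfonylhydrazone of 5 | C[C@@]1(CCC2(C)OCCO2)/C(=N/NS(=O)(=O)c2c(C(C)C)cc(C(C)C)cc2C(C)C)CCC[C@@H]1O | intermediate
7 | C4 vinyllithium C10 lithium alkoxide (not isolated) | C[C@@]1(CCC2(C)OCCO2)C([Li])=CCC[C@@H]1O[Li] | intermediate
8 | 10α-hydroxy cyclohexene with C3=C4 and C15 on C4 | C[C@@]1(CCC2(C)OCCO2)C(C)=CCC[C@@H]1O | intermediate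
9 | 3α,4α-epoxide of 8 | C[C@@]1(CCC2(C)OCCO2)[C@]3(C)O[C@@H]3CC[C@@H]1O | intermediate
10 | 3α,10α-diol with exocyclic C4=C15 | O[C@@H]1CC[C@H](O)[C@](C)(CCC2(C)OCCO2)C1=C | intermediate
11 | 3α,10α-diol with 4β-methyl | O[C@@H]1CC[C@H](O)[C@](C)(CCC2(C)OCCO2)[C@H]1C | intermediate
12 | 3α-TBS ether of 11 | CC(C)(C)[Si](C)(C)O[C@@H]1CC[C@H](O)[C@](C)(CCC2(C)OCCO2)[C@H]1C | intermediate
13 | cyclohexene C10=C1 with ketal chain | CC(C)(C)[Si](C)(C)O[C@@H]1CC=C[C@](C)(CCC2(C)OCCO2)[C@H]1C | intermediate
14 | cyclohexene with 3-oxobutyl chain | CC(C)(C)[Si](C)(C)O[C@@H]1CC=C[C@](C)(CCC(C)=O)[C@H]1C | intermediate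
15 | terminal potassium enolate of 14 (not isolated) | CC(C)(C)[Si](C)(C)O[C@@H]1CC=C[C@](C)(CCC(=C)[O-])[C@H]1C.[K+] | intermediate
16 | cyclohexene with 4-hydroxy-3-oxobutyl chain | CC(C)(C)[Si](C)(C)O[C@@H]1CC=C[C@](C)(CCC(=O)CO)[C@H]1C | intermediate
17 | ene precursor, cyclohexene with 3,4-dioxobutyl chain on C5 | CC(C)(C)[Si](C)(C)O[C@@H]1CC=C[C@](C)(CCC(=O)C=O)[C@H]1C | intermediate
18 | ene product, cis-fused 9α-hydroxy-8-oxo-octalin with C1=C2 | CC(C)(C)[Si](C)(C)O[C@@H]1C=C[C@@H]2[C@H](O)C(=O)CC[C@]2(C)[C@H]1C | intermediate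
19 | 9α-TIPS ether of 18 | CC(C)(C)[Si](C)(C)O[C@@H]1C=C[C@@H]2[C@H](O[Si](C(C)C)(C(C)C)C(C)C)C(=O)CC[C@]2(C)[C@H]1C | intermediate
20 | 9α-OTIPS cis-decal-8-one | CC(C)(C)[Si](C)(C)O[C@@H]1CC[C@@H]2[C@H](O[Si](C(C)C)(C(C)C)C(C)C)C(=O)CC[C@]2(C)[C@H]1C | intermediate
21 | 9β-OTIPS cis-decal-8-one | CC(C)(C)[Si](C)(C)O[C@@H]1CC[C@@H]2[C@@H](O[Si](C(C)C)(C(C)C)C(C)C)C(=O)CC[C@]2(C)[C@H]1C | intermediate
22 | hydroxyacetone | CC(=O)CO | starting material
23 | 1-(tert-butyldiphenylsilyloxy)propan-2-one | CC(=O)CO[Si](c1ccccc1)(c1ccccc1)C(C)(C)C | intermediate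
24 | C7=C8 lithium enolate of 21 (not isolated) | CC(C)(C)[Si](C)(C)O[C@@H]1CC[C@@H]2[C@@H](O[Si](C(C)C)(C(C)C)C(C)C)C([O-])=CC[C@]2(C)[C@H]1C.[Li+] | intermediate
25 | C7 aldol adduct (C7 and C11 epimer mixture, both centres erased in step 20) | CC(C)(C)[Si](C)(C)O[C@@H]1CC[C@@H]2[C@@H](O[Si](C(C)C)(C(C)C)C(C)C)C(=O)C(C(C)(O)CO[Si](c3ccccc3)(c3ccccc3)C(C)(C)C)C[C@]2(C)[C@H]1C | intermediate
26 | C11 mesylate of 25 (not isolated) | CC(C)(C)[Si](C)(C)O[C@@H]1CC[C@@H]2[C@@H](O[Si](C(C)C)(C(C)C)C(C)C)C(=O)C(C(C)(OS(C)(=O)=O)CO[Si](c3ccccc3)(c3ccccc3)C(C)(C)C)C[C@]2(C)[C@H]1C | intermediate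
27 | (Z)-7(11)-alkylidene enone, fully silylated | CC(C)(C)[Si](C)(C)O[C@@H]1CC[C@@H]2[C@@H](O[Si](C(C)C)(C(C)C)C(C)C)C(=O)/C(=C(/C)CO[Si](c3ccccc3)(c3ccccc3)C(C)(C)C)C[C@]2(C)[C@H]1C | intermediate
28 | 3α-alcohol of 27 | O[C@@H]1CC[C@@H]2[C@@H](O[Si](C(C)C)(C(C)C)C(C)C)C(=O)/C(=C(/C)CO[Si](c3ccccc3)(c3ccccc3)C(C)(C)C)C[C@]2(C)[C@H]1C | intermediate
29 | (E)-oct-2-enal | CCCCC/C=C/C=O | starting material
30 | (E)-non-3-en-1-yne | CCCCC/C=C/C#C | intermediate
31 | (1E,3E)-dimethyl(2-methylnona-1,3-dienyl)alane (not isolated) | CCCCC/C=C/C(C)=C/[Al](C)C | intermediate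
32 | (1E,3E)-1-iodo-2-methylnona-1,3-diene | CCCCC/C=C/C(C)=C/I | intermediate
33 | acrylic acid | C=CC(=O)O | starting material
34 | (2E,4E,6E)-5-methyldodeca-2,4,6-trienoic acid | CCCCC/C=C/C(C)=C/C=C/C(=O)O | intermediate
35 | 3α-trienoate with 9β-OTIPS and C12–OTBDPS | CCCCC/C=C/C(C)=C/C=C/C(=O)O[C@@H]1CC[C@@H]2[C@@H](O[Si](C(C)C)(C(C)C)C(C)C)C(=O)/C(=C(/C)CO[Si](c3ccccc3)(c3ccccc3)C(C)(C)C)C[C@]2(C)[C@H]1C | intermediate
36 | CNP0226738.1, 3α-[(2E,4E,6E)-5-methyldodeca-2,4,6-trienoyloxy]-9β,12-dihydroxy-10βH-eremophil-7(11)Z-en-8-one | CCCCC/C=C/C(C)=C/C=C/C(=O)O[C@@H]1CC[C@@H]2[C@@H](O)C(=O)/C(=C(/C)CO)C[C@]2(C)[C@H]1C | target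

Total step count: 26. Longest linear sequence: 22 steps (steps 1–17, 19–21, 25 and 26). Step 18 and steps 22–24 are convergent side branches.

Steps most likely to fail

Step 14 (key step). The 1,2-disubstituted alkene may react too slowly, so that oligomerisation of the glyoxal, methyl transfer from aluminium or chloride capture takes over. The fallback keeps the C9–C10 disconnection but makes the closure stepwise. Starting from 17, chelating SnCl4 (CH2Cl2, −78 °C) should trigger a Prins cyclisation with an equatorial, chelated oxygen and chloride capture at C1. This gives the 1β-chloro-9β-hydroxy cis-decal-8-one F1. Bu3SnH with AIBN removes the chlorine to give the saturated 9β-ketol F2. Silylation with i-Pr3SiOTf and 2,6-lutidine then rejoins the route at 21, bypassing 18–20.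

Step 20. Poor control of the alkylidene geometry, or drift into deconjugated isomers during the elimination, would erode the supply of the Z isomer. The fallback locks the geometry in a ring. Starting from 21, the lithium enolate is added to 1,1-dimethoxyacetone to give the aldol acetal F3. Pyridinium p-toluenesulfonate in warm toluene cyclodehydrates it to the fused 3-methylfuran F4. N-bromosuccinimide with NaHCO3 in aqueous acetone at −15 °C opens the furan stereospecifically to the (Z)-keto enal F5. NaBH(OAc)3 reduces only the aldehyde to the (Z)-hydroxy enone F6, and t-BuPh2SiCl with imidazole rejoins the route at 27.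

Step 17. Slow enolisation of the equatorial C9–H, or silyl migration within the enolate, could leave the epimerisation incomplete or unclean. The fallback inverts C9 by substitution instead of equilibration. Starting from 18, Tf2O and pyridine give the 9α-triflate F7. Bu4NNO2 displaces the axial, carbonyl-activated leaving group with inversion, and hydrolysis of the nitrite ester on work-up gives the 9β-hydroxy octalin F8. Treatment with i-Pr3SiOTf and 2,6-lutidine gives the 9β-TIPS ether F9, and hydrogenation over Pd/C rejoins the route at 21.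

Further compounds
F1 | step 14 | 1β-chloro-9β-hydroxy-3α-OTBS cis-decal-8-one | CC(C)(C)[Si](C)(C)O[C@@H]1C[C@@H](Cl)[C@@H]2[C@@H](O)C(=O)CC[C@]2(C)[C@H]1C
F2 | step 14 | 9β-hydroxy-3α-OTBS cis-decal-8-one | CC(C)(C)[Si](C)(C)O[C@@H]1CC[C@@H]2[C@@H](O)C(=O)CC[C@]2(C)[C@H]1C
F3 | step 20 | C7 aldol adduct of 21 with 1,1-dimethoxyacetone (epimer mixture at C7 and C11) | CC(C)(C)[Si](C)(C)O[C@@H]1CC[C@@H]2[C@@H](O[Si](C(C)C)(C(C)C)C(C)C)C(=O)C(C(C)(O)C(OC)OC)C[C@]2(C)[C@H]1C
F4 | step 20 | 3-methylfuran fused at C7–C8 | CC(C)(C)[Si](C)(C)O[C@@H]1CC[C@@H]2[C@@H](O[Si](C(C)C)(C(C)C)C(C)C)c3occ(C)c3C[C@]2(C)[C@H]1C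
F5 | step 20 | (Z)-8-oxo-7(11)-en-12-al | CC(C)(C)[Si](C)(C)O[C@@H]1CC[C@@H]2[C@@H](O[Si](C(C)C)(C(C)C)C(C)C)C(=O)/C(=C(/C)C=O)C[C@]2(C)[C@H]1C
F6 | step 20 | (Z)-12-hydroxy-7(11)-en-8-one | CC(C)(C)[Si](C)(C)O[C@@H]1CC[C@@H]2[C@@H](O[Si](C(C)C)(C(C)C)C(C)C)C(=O)/C(=C(/C)CO)C[C@]2(C)[C@H]1C
F7 | step 17 | 9α-triflate of 18 | CC(C)(C)[Si](C)(C)O[C@@H]1C=C[C@@H]2[C@H](OS(=O)(=O)C(F)(F)F)C(=O)CC[C@]2(C)[C@H]1C
F8 | step 17 | cis-fused 9β-hydroxy-8-oxo-octalin with C1=C2 | CC(C)(C)[Si](C)(C)O[C@@H]1C=C[C@@H]2[C@@H](O)C(=O)CC[C@]2(C)[C@H]1C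
F9 | step 17 | 9β-TIPS ether of F8 | CC(C)(C)[Si](C)(C)O[C@@H]1C=C[C@@H]2[C@@H](O[Si](C(C)C)(C(C)C)C(C)C)C(=O)CC[C@]2(C)[C@H]1C
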